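## Structural features

Gymcononopin D (24) is an achiral bibenzyl in which ring A, a 3,5-dimethoxyphenyl ring, is joined from its C1 through a CH2CH2 bridge to ring B, a 3-hydroxyphenyl ring, and carries at C2 a CH2 group that links it to ring C, a 4-hydroxyphenyl ring. No stereocentre, ring fusion or heterocycle is present, so nothing has to be controlled except the positions of the substituents on ring A. Ring A is 1,2,3,5-tetrasubstituted: the two carbon substituents sit side by side at C1 and C2, C2 is wedged between C1 and the C3 methoxy group, and the second methoxy group is at C5. The real difficulty is to bring a benzyl group to the crowded C2 position next to a second carbon arm, because direct electrophilic substitution of a 3,5-dimethoxyphenyl derivative can also go to C4, between the two methoxy groups. The fragile features are the two free phenols, which must be masked while organometallic reagents are used, the electron-rich ring A, which is open to electrophilic attack and, in silylated precursors, to protodesilylation, and the doubly benzylic CH2 between rings A and C. The key step exploits the C1–CH2 and C2–CH2 bonds of ring A beside the C3 methoxy group: this is the substitution pattern of 3,5-dimethoxybenzyne, which accepts a carbon nucleophile at C1 and an acyl group at C2, so a beta-ketoester that already contains ring C can deliver both arms in one operation.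

## Logic of the disconnections

24 to 21. The two phenolic O–H bonds are traced back to O–CH2Ph bonds and the two C–H bonds of the bridge carbon next to ring B to a C=O. All three changes are undone by one hydrogenation over Pd/C, so the phenols stay masked through every organometallic step and no separate deprotection is needed. The demand on the forward step is complete hydrogenolysis of the aryl ketone to CH2 without saturation of an arene.

21 to 17 and 19. The bond between the carbonyl carbon and C1 of ring B is cut. This removes ring B as a simple aryl nucleophile, 19, formed in the flask from 18, and leaves ring A with a two-carbon acyl arm in 17. The forward step must stop after one addition and must add faster than it deprotonates the benzylic CH2 of 17.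

17 to 16. The C(O)–N bond is exchanged for the C(O)–OMe bond. The methyl ester of 16 is the group the key step delivers, so this is a pure change of acyl leaving group. The forward aminolysis must not touch the benzyl ether.

16 to 14. The two C–H bonds of the CH2 between rings A and C are traced to a C=O. The diaryl ketone is the form in which ring C arrives at C2. The forward reduction must take this ketone to CH2 while the ester and the benzyl ether survive, which the strong cation stabilisation by both oxygenated rings should allow.

14 to 8 and 10. The ring A C1–CH2 bond and the ring A C2–C(=O) bond are cut together. This is the largest simplification of the route: ring A becomes aryne 11, released from 8, and the acetate and aroyl arms become the two halves of the alpha-carbon to acyl bond of 10. The forward step needs the enolate carbon to attack C1 and not C2 of the unsymmetrical aryne.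

10 to 9. The CH2–CO2Me bond is cut, leaving an aryl methyl ketone and dimethyl carbonate. The forward Claisen condensation is driven by deprotonation of its product.

8 to 6 to 2 to 1. The O–S bond of the triflate, the ring C–Si bond and the O–C(O) bond of the carbamate are cut in turn, which leads back to a symmetrical phenol. The forward lithiation must occur between the carbamate and a methoxy group and not between the two methoxy groups. The carbamate, the stronger directing group, should secure this.

## Other disconnections considered

Alternative 1: Ring A is taken apart completely. Its C1–C2 and C3–C4 bonds are cut so that the six ring carbons come from dimethyl 2-[4-(benzyloxy)benzyl]malonate A1 and (E)-6-[3-(benzyloxy)phenyl]hex-3-en-2-one A2. In the forward key step NaOMe would add the carbanion of A1 to the beta-carbon of A2, and the methyl ketone enolate would then close onto one ester to give the cyclohexanedione A3.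
- In favour: every substituent position is fixed by connectivity, so the regiochemical question of the aryne route does not arise; on this point the alternative is the better plan. The reagents are cheap, and no organolithium or fluoride chemistry is needed.
- Against: the Michael addition must join a fully substituted malonate carbon to a beta-alkyl enone, a crowded and reversible bond formation. A3 is still far from ring A: the angular ester must be removed, the dione dehydrogenated to the resorcinol and both oxygens methylated, all in the presence of two benzyl ethers. Two stereocentres are made only to be erased.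
- Comparison: the chosen plan starts from a ring that is already aromatic and already carries both methoxy groups, so it spends no steps on oxidation level. Mechanistically the alternative rests on robust enolate chemistry applied to a hindered case, while the aryne insertion has close analogy for this aryne and nucleophile class. The step counts should be about equal.

Alternative 2: The two bonds flanking the bridge, ring A C1–CH and CH2–ring B C1, are cut, with a vinyl boronate as two-carbon linchpin. The aryllithium from 2-[4-(benzyloxy)benzyl]-1-bromo-3,5-dimethoxybenzene A4 would form an ate complex with 4,4,5,5-tetramethyl-2-vinyl-1,3,2-dioxaborolane A5. Oxidative addition of 3-(benzyloxy)phenyl trifluoromethanesulfonate A6 to zerovalent palladium, generated from Pd(OAc)2 and a ferrocenyl bisphosphine, would give an arylpalladium species of divalent palladium. This would trigger 1,2-migration of the ring A aryl group from boron to carbon and lead to the boronate A7.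
- In favour: three components are joined and the whole bridge is built in one step. In convergence and probably in step count this alternative is the equal or the better of the chosen plan.
- Against: the key step does not solve the real difficulty. The adjacent carbon substituents at C1 and C2 must already be present in A4, whose regioselective preparation is a separate problem. The migrating aryl group carries an ortho benzyl substituent, which should slow the 1,2-shift. Boron is not wanted in the target, so a protodeboronation must follow, and the stereocentre of A7 and any enantiocontrol by the ligand are wasted.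
- Comparison: the chosen plan is longer but its key step sets the ring A pattern itself. Alternative 2 is superior only for the bridge.

Alternative 3: The C6–C1 and C3–C2 bonds of ring A are cut, so the ring is assembled from the Brassard diene [(1,3-dimethoxybuta-1,3-dien-1-yl)oxy]trimethylsilane A8 and the ynone 1-[4-(benzyloxy)phenyl]-5-[3-(benzyloxy)phenyl]pent-2-yn-1-one A9. In the forward step the nucleophilic CH2 terminus of A8 would bond to the beta-carbon of A9 and the ketene acetal carbon to the alpha-carbon. Loss of methanol and of the silyl group would aromatise the adduct to the benzophenone A10.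
- In favour: like the chosen plan it gives an aromatic ring A with the aroyl group at C2, but A10 already contains ring B and the whole carbon skeleton; on this point it is better. Only O-methylation, carbonyl reduction and debenzylation would remain, three steps against four. The regiochemistry follows from polarity matching, which should be as reliable as the aryne distortion.
- Against: A9 needs a terminal alkyne precursor that has to be made in several steps, and A8 is moisture-sensitive and must be prepared. A beta-alkyl ynone is a modest dienophile, so open-chain Michael adducts and diene desilylation could compete. The C3 oxygen of A10 arrives as a hydrogen-bonded phenol that needs a separate methylation.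
- Comparison: the reduction of the hindered diaryl ketone is the same problem in both plans, and overall step economy should be about equal. The chosen plan is preferred because ring A comes from a cheap symmetrical phenol and the key step has direct analogy with the same aryne.

Key step: step 5

Remark: where a product is present before work-up only as its own salt (the DBU salt of 7 in step 3, the sodium enolate of 10 in step 4), it is listed in its neutral form.

## Route

Step 1
Reactants: 1 3,5-dimethoxyphenol
Product: 2 3,5-dimethoxyphenyl N-isopropylcarbamate
Conditions: iPrNCO (1.5 equiv), Et3N (0.2 equiv), CH2Cl2, rt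
Reagents that add atoms: isopropyl isocyanate, CC(C)N=C=O
Why: Base-catalysed addition of the phenol O–H to the isocyanate (carbamoylation) should proceed cleanly with an electron-rich phenol. It installs a strong directing group for ortho-metalation that can later be removed by elimination.

Step 2
Reactants: 2 3,5-dimethoxyphenyl N-isopropylcarbamate
Product: 6 3,5-dimethoxy-2-(trimethylsilyl)phenyl N-isopropylcarbamate, via N-silyl carbamate 3 (not isolated), via ortho-lithiated carbamate 4 (not isolated), via C,N-bis-silyl carbamate 5 (not isolated)
Conditions: TBSOTf (1.1 equiv), TMEDA (1.1 equiv), Et2O, 0 °C to rt; then TMEDA (2 equiv), n-BuLi (2.2 equiv), −78 °C; then TMSCl (3.5 equiv), −78 °C to rt; aq NaHSO4 work-up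
Reagents that add atoms: chlorotrimethylsilane, C[Si](C)(C)Cl
Why: Directed ortho-metalation: the N–H is first masked as N-silyl carbamate 3, then n-BuLi/TMEDA lithiates the ring carbon between the carbamate and a methoxy group (the two such sites are equivalent by symmetry), since the carbamate outranks methoxy as a director. TMSCl traps aryllithium 4 at low temperature, before an anionic Fries shift can occur, and the acidic work-up removes the N-silyl group of 5.

Step 3
Reactants: 6 3,5-dimethoxy-2-(trimethylsilyl)phenyl N-isopropylcarbamate
Product: 8 3,5-dimethoxy-2-(trimethylsilyl)phenyl trifluoromethanesulfonate, via 3,5-dimethoxy-2-(trimethylsilyl)phenol 7 (not isolated)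
Conditions: DBU (1.5 equiv), Et2NH (1.2 equiv), MeCN, 40 °C; then PhNTf2 (1.5 equiv), rt
Reagents that add atoms: N-phenylbis(trifluoromethanesulfonimide), O=S(=O)(N(c1ccccc1)S(=O)(=O)C(F)(F)F)C(F)(F)F
Why: E1cB cleavage of the secondary carbamate (DBU removes the N–H, the phenoxide leaves, Et2NH scavenges the isocyanate as a urea) is followed by O-sulfonylation of the phenoxide in the same flask. Not isolating 7 should prevent protodesilylation of this very electron-rich silylphenol.

Step 4
Reactants: 9 4'-(benzyloxy)acetophenone
Product: 10 methyl 3-[4-(benzyloxy)phenyl]-3-oxopropanoate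
Conditions: NaH (2.5 equiv), (MeO)2CO (3 equiv), THF, reflux; then 1 M aq HCl, 0 °C
Reagents that add atoms: dimethyl carbonate, COC(=O)OC
Why: Crossed Claisen condensation: the ketone enolate is acylated by dimethyl carbonate, and irreversible deprotonation of the beta-ketoester drives the reaction. The aryl benzyl ether is inert to NaH.

Step 5
Reactants: 8 3,5-dimethoxy-2-(trimethylsilyl)phenyl trifluoromethanesulfonate; 10 methyl 3-[4-(benzyloxy)phenyl]-3-oxopropanoate
Product: 14 methyl 2-{2-[4-(benzyloxy)benzoyl]-3,5-dimethoxyphenyl}acetate, via 3,5-dimethoxybenzyne 11 (not isolated), via aryl carbanion adduct 12 (not isolated), via benzocyclobutenoxide 13 (not isolated)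
Conditions: 8 (1.25 equiv), 10 (1.0 equiv), CsF (2.5 equiv), MeCN (0.2 M), 80 °C
Reagents that add atoms: none
Why: Fluoride attacks the silicon of 8 and the ortho triflate is expelled, which gives aryne 11, while CsF also converts 10 into its cesium enolate. The enolate carbon adds to C1 of 11, the aryne terminus remote from the C3 methoxy group, and leaves carbanion 12 at C2. This carbanion adds to the neighbouring aryl ketone carbonyl in a 4-exo-trig closure to give benzocyclobutenoxide 13, whose strained ring opens by cleavage of the former alpha-carbon to acyl bond; the benzylic ester enolate so released is protonated by a further molecule of 10. The closest known reaction type is the fluoride-induced acyl-alkylation of arynes with beta-ketoesters, a formal insertion of the aryne into a carbon–carbon sigma bond. The four-membered ring of 13 is the only ring closed and it does not survive, and the stereocentres of 12 and 13 are erased, so 14 contains neither a new ring nor a stereocentre. The step needs regioselective addition to an unsymmetrical aryne: the inductively withdrawing C3 methoxy group distorts the aryne towards attack at C1 and stabilises the negative charge that develops at C2, and the remote C5 methoxy group should not override this. Carbon over oxygen arylation is favoured by the soft cesium enolate in MeCN, and the aprotic medium should let ring closure of 12 outrun its protonation, which would give only an alpha-aryl ketoester.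

Step 6
Reactants: 14 methyl 2-{2-[4-(benzyloxy)benzoyl]-3,5-dimethoxyphenyl}acetate
Product: 16 methyl 2-{2-[4-(benzyloxy)benzyl]-3,5-dimethoxyphenyl}acetate, via diarylmethanol 15 (not isolated)
Conditions: Et3SiH (4 equiv), CF3CO2H/CH2Cl2 (1:4), 0 °C to rt
Reagents that add atoms: none
Why: Ionic hydrogenation: the protonated diaryl ketone takes hydride from Et3SiH to give carbinol 15, which ionises to a diarylmethyl cation stabilised by both oxygenated rings and is reduced a second time. The ester, the aryl benzyl ether and the methyl ethers do not ionise under these conditions.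

Step 7
Reactants: 16 methyl 2-{2-[4-(benzyloxy)benzyl]-3,5-dimethoxyphenyl}acetate
Product: 17 2-{2-[4-(benzyloxy)benzyl]-3,5-dimethoxyphenyl}-N-methoxy-N-methylacetamide
Conditions: MeNH(OMe)·HCl (1.6 equiv), iPrMgCl (3.2 equiv), THF, −20 °C to 0 °C
Reagents that add atoms: N,O-dimethylhydroxylamine hydrochloride, CNOC.Cl
Why: Direct aminolysis of the ester by the chloromagnesium amide of N,O-dimethylhydroxylamine, which is formed in the flask and is strongly nucleophilic but only weakly basic. The resulting Weinreb amide allows a single aryl addition in the next step.

Step 8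
Reactants: 17 2-{2-[4-(benzyloxy)benzyl]-3,5-dimethoxyphenyl}-N-methoxy-N-methylacetamide; 18 1-(benzyloxy)-3-bromobenzene
Product: 21 2-{2-[4-(benzyloxy)benzyl]-3,5-dimethoxyphenyl}-1-[3-(benzyloxy)phenyl]ethan-1-one, via 3-(benzyloxy)phenylmagnesium bromide 19 (not isolated), via tetrahedral magnesium chelate 20 (not isolated)
Conditions: 18 (1.6 equiv), Mg turnings (1.8 equiv), cat. I2, THF, 40 °C; then 17 (1.0 equiv), THF, 0 °C to rt; aq NH4Cl
Reagents that add atoms: none
Why: Weinreb ketone synthesis: Mg inserts into the C–Br bond of 18 and Grignard reagent 19 adds once to the amide carbonyl. The five-membered N-methoxy chelate 20 persists until hydrolysis, so no tertiary alcohol should form.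

Step 9
Reactants: 21 2-{2-[4-(benzyloxy)benzyl]-3,5-dimethoxyphenyl}-1-[3-(benzyloxy)phenyl]ethan-1-one
Product: 24 Gymcononopin D, 3-{2-[2-(4-hydroxybenzyl)-3,5-dimethoxyphenyl]ethyl}phenol, via debenzylated ketone 22 (not isolated), via benzylic carbinol 23 (not isolated)
Conditions: H2 (3 bar), 10% Pd/C, AcOH/EtOAc (1:1), cat. HClO4, rt to 40 °C
Reagents that add atoms: none
Why: Catalytic hydrogenolysis over Pd/C cleaves both benzyl–oxygen bonds and reduces the aryl ketone to benzylic carbinol 23, whose acid-assisted C–O hydrogenolysis gives the CH2CH2 bridge. The diarylmethane CH2, the methyl ethers and the arene rings should be inert to Pd/C at this pressure.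

## Compound list

1 | 3,5-dimethoxyphenol | COc1cc(O)cc(OC)c1 | starting material
2 | 3,5-dimethoxyphenyl N-isopropylcarbamate | COc1cc(OC)cc(OC(=O)NC(C)C)c1 | intermediate
3 | 3,5-dimethoxyphenyl N-(tert-butyldimethylsilyl)-N-isopropylcarbamate (formed in the flask, not isolated) | COc1cc(OC)cc(OC(=O)N(C(C)C)[Si](C)(C)C(C)(C)C)c1 | intermediate
4 | {2-[({tert-butyl(dimethyl)silyl}(isopropyl)carbamoyl)oxy]-4,6-dimethoxyphenyl}lithium (formed in the flask, not isolated) | COc1cc(OC)c([Li])c(OC(=O)N(C(C)C)[Si](C)(C)C(C)(C)C)c1 | intermediate
5 | 3,5-dimethoxy-2-(trimethylsilyl)phenyl N-(tert-butyldimethylsilyl)-N-isopropylcarbamate (formed in the flask, not isolated) | COc1cc(OC)c([Si](C)(C)C)c(OC(=O)N(C(C)C)[Si](C)(C)C(C)(C)C)c1 | intermediate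
6 | 3,5-dimethoxy-2-(trimethylsilyl)phenyl N-isopropylcarbamate | COc1cc(OC)c([Si](C)(C)C)c(OC(=O)NC(C)C)c1 | intermediate
7 | 3,5-dimethoxy-2-(trimethylsilyl)phenol (formed in the flask, not isolated) | COc1cc(OC)c([Si](C)(C)C)c(O)c1 | intermediate
8 | 3,5-dimethoxy-2-(trimethylsilyl)phenyl trifluoromethanesulfonate | COc1cc(OC)c([Si](C)(C)C)c(OS(=O)(=O)C(F)(F)F)c1 | intermediate
9 | 4'-(benzyloxy)acetophenone | CC(=O)c1ccc(OCc2ccccc2)cc1 | starting material
10 | methyl 3-[4-(benzyloxy)phenyl]-3-oxopropanoate | COC(=O)CC(=O)c1ccc(OCc2ccccc2)cc1 | intermediate
11 | 3,5-dimethoxybenzyne (formed in the flask, not isolated) | COC1=CC(OC)=CC#C1 | intermediate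
12 | cesium 2-{1-[4-(benzyloxy)phenyl]-3-methoxy-1,3-dioxopropan-2-yl}-4,6-dimethoxybenzen-1-ide (racemic; formed in the flask, not isolated) | COC(=O)C(C(=O)c1ccc(OCc2ccccc2)cc1)c1cc(OC)cc(OC)[c-]1.[Cs+] | intermediate
13 | cesium 7-[4-(benzyloxy)phenyl]-3,5-dimethoxy-8-(methoxycarbonyl)bicyclo[4.2.0]octa-1,3,5-trien-7-olate (diastereomer mixture; formed in the flask, not isolated) | COC(=O)C1c2cc(OC)cc(OC)c2C1([O-])c1ccc(OCc2ccccc2)cc1.[Cs+] | intermediate
14 | methyl 2-{2-[4-(benzyloxy)benzoyl]-3,5-dimethoxyphenyl}acetate | COC(=O)Cc1cc(OC)cc(OC)c1C(=O)c1ccc(OCc2ccccc2)cc1 | intermediate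
15 | methyl 2-(2-{[4-(benzyloxy)phenyl](hydroxy)methyl}-3,5-dimethoxyphenyl)acetate (racemic; formed in the flask, not isolated) | COC(=O)Cc1cc(OC)cc(OC)c1C(O)c1ccc(OCc2ccccc2)cc1 | intermediate
16 | methyl 2-{2-[4-(benzyloxy)benzyl]-3,5-dimethoxyphenyl}acetate | COC(=O)Cc1cc(OC)cc(OC)c1Cc1ccc(OCc2ccccc2)cc1 | intermediate
17 | 2-{2-[4-(benzyloxy)benzyl]-3,5-dimethoxyphenyl}-N-methoxy-N-methylacetamide | CON(C)C(=O)Cc1cc(OC)cc(OC)c1Cc1ccc(OCc2ccccc2)cc1 | intermediate
18 | 1-(benzyloxy)-3-bromobenzene | Brc1cccc(OCc2ccccc2)c1 | starting material
19 | 3-(benzyloxy)phenylmagnesium bromide (formed in the flask, not isolated) | Br[Mg]c1cccc(OCc2ccccc2)c1 | intermediate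
20 | bromomagnesium 2-{2-[4-(benzyloxy)benzyl]-3,5-dimethoxyphenyl}-1-[3-(benzyloxy)phenyl]-1-[methoxy(methyl)amino]ethan-1-olate (racemic; formed in the flask, not isolated) | CON(C)C(O[Mg]Br)(Cc1cc(OC)cc(OC)c1Cc1ccc(OCc2ccccc2)cc1)c1cccc(OCc2ccccc2)c1 | intermediate
21 | 2-{2-[4-(benzyloxy)benzyl]-3,5-dimethoxyphenyl}-1-[3-(benzyloxy)phenyl]ethan-1-one | O=C(Cc1cc(OC)cc(OC)c1Cc1ccc(OCc2ccccc2)cc1)c1cccc(OCc2ccccc2)c1 | intermediate
22 | 2-[2-(4-hydroxybenzyl)-3,5-dimethoxyphenyl]-1-(3-hydroxyphenyl)ethan-1-one (formed in the flask, not isolated) | O=C(Cc1cc(OC)cc(OC)c1Cc1ccc(O)cc1)c1cccc(O)c1 | intermediate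
23 | 4-({2-[2-hydroxy-2-(3-hydroxyphenyl)ethyl]-4,6-dimethoxyphenyl}methyl)phenol (racemic; formed in the flask, not isolated) | OC(Cc1cc(OC)cc(OC)c1Cc1ccc(O)cc1)c1cccc(O)c1 | intermediate
24 | Gymcononopin D, 3-{2-[2-(4-hydroxybenzyl)-3,5-dimethoxyphenyl]ethyl}phenol | COc1cc(CCc2cccc(O)c2)c(Cc2ccc(O)cc2)c(OC)c1 | target

## Step count and least certain steps

Total step count: 9 steps. Longest linear sequence: 8 steps (steps 1, 2, 3, 5, 6, 7, 8 and 9, from 1 to 24); step 4 is a one-step side branch.

Step 5 (key step). The most likely failures are addition of the enolate at the wrong aryne terminus, protonation of carbanion 12 before it closes onto the ketone (leaving plain alpha-arylation), and arylation on the enolate oxygen. The cause is that the aroyl ketone is less electrophilic than an alkyl ketone and the aryne is short-lived. The fallback abandons the aryne for a Friedel–Crafts acylation. It sets out from 9, which aqueous NaOCl should oxidise in a haloform reaction to 4-(benzyloxy)benzoic acid F1. (CF3CO)2O would convert F1 in the flask into 4-(benzyloxy)benzoic trifluoroacetic anhydride F2. With cat. H3PO4, F2 should acylate purchased methyl 2-(3,5-dimethoxyphenyl)acetate F3 at the ring position next to the acetate arm and para to a methoxy group. This gives 14, where the route is rejoined.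

Step 2. The risks are lithiation between the two methoxy groups instead of next to the carbamate, and migration of the carbamoyl group to carbon if the aryllithium warms before silylation. The fallback replaces steps 1 to 3 by a halogen-based sequence and sets out from 1. NBS in CH2Cl2 at −78 °C should brominate mainly next to the hydroxyl group to give 2-bromo-3,5-dimethoxyphenol F4, and HMDS should silylate it to (2-bromo-3,5-dimethoxyphenoxy)trimethylsilane F5. n-BuLi at −100 °C would effect bromine–lithium exchange, and a 1,3 shift of silicon from oxygen to carbon (retro-Brook) would give lithium 3,5-dimethoxy-2-(trimethylsilyl)phenoxide F6. Tf2O would trap F6 as 8, where the route is rejoined.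

Step 6. The reduction may stall at the carbinol stage, because hydride transfer from a silane to the hindered carbonyl is slow. The intermediate cation may be captured by the neighbouring ester carbonyl with loss of the methyl group. Acidolysis of the benzyl ether and ipso-protonation of ring A with loss of the aroyl group are further risks. The fallback separates hydride delivery from ionisation and sets out from 14. NaBH4 in MeOH/THF should reduce the ketone to 15, which with cat. TsOH is allowed to close to 1-[4-(benzyloxy)phenyl]-6,8-dimethoxyisochroman-3-one F7. Et3SiH with BF3·OEt2 in CH2Cl2 at −40 to 0 °C should ionise the doubly benzylic lactone C–O bond and reduce the cation to 2-{2-[4-(benzyloxy)benzyl]-3,5-dimethoxyphenyl}acetic acid F8. Coupling of F8 with MeNH(OMe)·HCl (EDC·HCl, HOBt, iPr2NEt) gives 17, where the route is rejoined.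

Step 8. The basic Grignard reagent 19 may deprotonate the benzylic CH2 of 17 instead of adding, which would return 17 on work-up. The fallback uses a more electrophilic carbonyl and a less basic nucleophile and sets out from 17. iBu2AlH in THF at −78 °C should give 2-{2-[4-(benzyloxy)benzyl]-3,5-dimethoxyphenyl}acetaldehyde F9. Addition of 19 premixed with anhydrous CeCl3 at −78 °C should give 2-{2-[4-(benzyloxy)benzyl]-3,5-dimethoxyphenyl}-1-[3-(benzyloxy)phenyl]ethan-1-ol F10. Hydrogenation of F10 under the conditions of step 9 leads directly to 24.

Step 9. Deoxygenation may remain incomplete, because the benzylic C–O bond next to the meta-oxygenated ring B is not strongly activated. The acid additive may also promote condensation of the ketone or of a benzylic cation with the electron-rich ring C. The fallback removes the oxygen by elimination and sets out from 21. NaBH4 should give carbinol F10, and cat. TsOH in toluene at 80 °C should dehydrate it to (E)-2-[4-(benzyloxy)benzyl]-1-{2-[3-(benzyloxy)phenyl]ethenyl}-3,5-dimethoxybenzene F11. H2 (1 atm) over 10% Pd/C in EtOAc/MeOH without acid should then saturate the alkene and cleave both benzyl ethers to give 24.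

## Further compounds

F1 | step 5 | 4-(benzyloxy)benzoic acid | OC(=O)c1ccc(OCc2ccccc2)cc1
F2 | step 5 | 4-(benzyloxy)benzoic trifluoroacetic anhydride | O=C(OC(=O)C(F)(F)F)c1ccc(OCc2ccccc2)cc1
F3 | step 5 | methyl 2-(3,5-dimethoxyphenyl)acetate (purchased) | COC(=O)Cc1cc(OC)cc(OC)c1
F4 | step 2 | 2-bromo-3,5-dimethoxyphenol | COc1cc(O)c(Br)c(OC)c1
F5 | step 2 | (2-bromo-3,5-dimethoxyphenoxy)trimethylsilane | COc1cc(O[Si](C)(C)C)c(Br)c(OC)c1
F6 | step 2 | lithium 3,5-dimethoxy-2-(trimethylsilyl)phenoxide | COc1cc(OC)c([Si](C)(C)C)c([O-])c1.[Li+]
F7 | step 6 | 1-[4-(benzyloxy)phenyl]-6,8-dimethoxyisochroman-3-one (racemic) | COc1cc2c(c(OC)c1)C(c1ccc(OCc3ccccc3)cc1)OC(=O)C2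
F8 | step 6 | 2-{2-[4-(benzyloxy)benzyl]-3,5-dimethoxyphenyl}acetic acid | OC(=O)Cc1cc(OC)cc(OC)c1Cc1ccc(OCc2ccccc2)cc1
F9 | step 8 | 2-{2-[4-(benzyloxy)benzyl]-3,5-dimethoxyphenyl}acetaldehyde | O=CCc1cc(OC)cc(OC)c1Cc1ccc(OCc2ccccc2)cc1
F10 | step 8 | 2-{2-[4-(benzyloxy)benzyl]-3,5-dimethoxyphenyl}-1-[3-(benzyloxy)phenyl]ethan-1-ol (racemic) | OC(Cc1cc(OC)cc(OC)c1Cc1ccc(OCc2ccccc2)cc1)c1cccc(OCc2ccccc2)c1
F11 | step 9 | (E)-2-[4-(benzyloxy)benzyl]-1-{2-[3-(benzyloxy)phenyl]ethenyl}-3,5-dimethoxybenzene | COc1cc(/C=C/c2cccc(OCc3ccccc3)c2)c(Cc2ccc(OCc3ccccc3)cc2)c(OC)c1
A1 | alternative 1 | dimethyl 2-[4-(benzyloxy)benzyl]malonate | COC(=O)C(Cc1ccc(OCc2ccccc2)cc1)C(=O)OC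
A2 | alternative 1 | (E)-6-[3-(benzyloxy)phenyl]hex-3-en-2-one | CC(=O)/C=C/CCc1cccc(OCc2ccccc2)c1
A3 | alternative 1 | methyl 1-[4-(benzyloxy)benzyl]-6-{2-[3-(benzyloxy)phenyl]ethyl}-2,4-dioxocyclohexane-1-carboxylate (diastereomer mixture) | COC(=O)C1(Cc2ccc(OCc3ccccc3)cc2)C(CCc2cccc(OCc3ccccc3)c2)CC(=O)CC1=O
A4 | alternative 2 | 2-[4-(benzyloxy)benzyl]-1-bromo-3,5-dimethoxybenzene | COc1cc(Br)c(Cc2ccc(OCc3ccccc3)cc2)c(OC)c1
A5 | alternative 2 | 4,4,5,5-tetramethyl-2-vinyl-1,3,2-dioxaborolane | C=CB1OC(C)(C)C(C)(C)O1
A6 | alternative 2 | 3-(benzyloxy)phenyl trifluoromethanesulfonate | O=S(=O)(Oc1cccc(OCc2ccccc2)c1)C(F)(F)F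
A7 | alternative 2 | 2-(1-{2-[4-(benzyloxy)benzyl]-3,5-dimethoxyphenyl}-2-[3-(benzyloxy)phenyl]ethyl)-4,4,5,5-tetramethyl-1,3,2-dioxaborolane (racemic) | COc1cc(C(Cc2cccc(OCc3ccccc3)c2)B2OC(C)(C)C(C)(C)O2)c(Cc2ccc(OCc3ccccc3)cc2)c(OC)c1
A8 | alternative 3 | [(1,3-dimethoxybuta-1,3-dien-1-yl)oxy]trimethylsilane (Brassard diene) | COC(=C)C=C(OC)O[Si](C)(C)C
A9 | alternative 3 | 1-[4-(benzyloxy)phenyl]-5-[3-(benzyloxy)phenyl]pent-2-yn-1-one | O=C(C#CCCc1cccc(OCc2ccccc2)c1)c1ccc(OCc2ccccc2)cc1
A10 | alternative 3 | [4-(benzyloxy)phenyl](2-{2-[3-(benzyloxy)phenyl]ethyl}-6-hydroxy-4-methoxyphenyl)methanone | COc1cc(O)c(C(=O)c2ccc(OCc3ccccc3)cc2)c(CCc2cccc(OCc3ccccc3)c2)c1
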